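**Plan** (ring numbering used throughout: C1 = acetoxy carbon, C2, C3, C4 = ketone, C5 = methyl-bearing carbon, C6–C8, C9/C10 = epoxide, C11 = ketone, C12 = isopropylidene carbon, C13, C14)
Retrosynthesis: move the C12 isopropylidene double bond back to an isopropenyl group, cut the fourteen-membered ring at C4–C5, then cut C11–C12 into a west half (C1–C4, C12–C14) and an east half (C5–C11).
Enabling feature: the acetoxy carbon C1 is gamma to the ketone C4, so O–C1–C2–C3–C4 is a latent five-membered lactone (oxolan-2-one) ring whose carbonyl is the acyl donor and whose ring oxygen becomes the acetate oxygen.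
Forward: the lactone allylic bromide comes from (R)-linalool plus CO, the epoxy aldehyde from hepta-1,6-diyne, and the two are joined at C11–C12 by chromium allylation.
Ring formation: a vinyllithium at C5 attacks the lactone carbonyl C4, which closes the carbocycle, opens the five-membered ring, and frees the C1 alkoxide for acetylation in the same flask.
Finish: hydrogenation of C5=CH2, oxidation at C11, shift of the isopropenyl double bond into conjugation.
Stereochemistry: C1 from (R)-linalool (the C1–O bond is never broken); C9/C10 from Sharpless epoxidation of the (E)-allylic alcohol with L-(+)-tartrate; C5 from catalyst-controlled hydrogenation; the centres formed at C11/C12 are transient.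

Key step: step 11

Remark on the chemistry: (R)-(−)-linalool of high enantiomeric purity is taken as commercial. The sense of induction in step 12 cannot be predicted for this macrocycle, so (S)-BINAP is written and the antipodal complex would be used if that is the one that gives 5S. Compounds 15–21 are carried as mixtures at C11/C12 and 22 as a mixture at C12, because both centres are removed by step 15.

Step 1
Reactants: 1 (R)-linalool
Product: 3 (5R)-5-methyl-5-(4-methylpent-3-en-1-yl)oxolan-2-ol (both C2 epimers), via hydroxy aldehyde 2 (not isolated)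
Conditions: Rh(acac)(CO)2 (0.5 mol %), PPh3 (5 mol %), CO/H2 1:1 (20 bar), toluene, 80 °C
Reagents that add atoms: carbon monoxide, [C-]#[O+]
Why: Rh-catalysed linear-selective hydroformylation adds H and CHO across the monosubstituted vinyl group only (the quaternary C1 blocks the branched acyl and the trisubstituted alkene is inert), and the gamma-hydroxy aldehyde 2 closes at once to the five-membered lactol, leaving the linalool stereocentre (C1) untouched.

Step 2
Reactants: 3 (5R)-5-methyl-5-(4-methylpent-3-en-1-yl)oxolan-2-ol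
Product: 4 (5R)-5-methyl-5-(4-methylpent-3-en-1-yl)oxolan-2-one
Conditions: PhI(OAc)2 (1.3 equiv), TEMPO (10 mol %), CH2Cl2, rt
Reagents that add atoms: none
Why: TEMPO-catalysed oxoammonium oxidation with PhI(OAc)2 as terminal oxidant converts a lactol into the lactone and does not touch the trisubstituted alkene.

Step 3
Reactants: 4 (5R)-5-methyl-5-(4-methylpent-3-en-1-yl)oxolan-2-one
Product: 5 (5R)-5-[(3E)-5-hydroxy-4-methylpent-3-en-1-yl]-5-methyloxolan-2-one
Conditions: SeO2 (0.3 equiv), t-BuOOH (3 equiv), salicylic acid (10 mol %), CH2Cl2, rt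
Reagents that add atoms: tert-butyl hydroperoxide, CC(C)(C)OO (oxygen passed on through catalytic selenium dioxide, O=[Se]=O)
Why: Catalytic SeO2 allylic oxidation (ene reaction followed by [2,3]-sigmatropic shift, reoxidation by t-BuOOH) is selective for the (E)-methyl group of a 2-methylalk-2-ene and should give the (E)-allylic alcohol, the lactone being inert.

Step 4
Reactants: 5 (5R)-5-[(3E)-5-hydroxy-4-methylpent-3-en-1-yl]-5-methyloxolan-2-one
Product: 6 (5R)-5-[(3E)-5-bromo-4-methylpent-3-en-1-yl]-5-methyloxolan-2-one
Conditions: CBr4 (1.3 equiv), PPh3 (1.4 equiv), CH2Cl2, 0 °C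
Reagents that add atoms: carbon tetrabromide, BrC(Br)(Br)Br
Why: Appel bromination converts the primary allylic alcohol into the bromide with retention of the (E) geometry at 0 °C, and the lactone is unaffected.

Step 5
Reactants: 7 hepta-1,6-diyne (threefold excess)
Product: 9 2-iodohept-1-en-6-yne, via iodoalkenylborane 8 (not isolated)
Conditions: B-iodo-9-BBN (1 equiv), hexane, 0 °C; then AcOH, 0 °C to rt; excess 7 recovered by distillation
Reagents that add atoms: B-iodo-9-borabicyclo[3.3.1]nonane, IB1C2CCCC1CCC2
Why: Haloboration: B-iodo-9-BBN adds syn across one terminal alkyne with iodine on the internal carbon, and protonolysis of the alkenyl C–B bond by acetic acid gives the 2-iodoalk-1-ene, the excess of symmetrical diyne keeping double addition low.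

Step 6
Reactants: 9 2-iodohept-1-en-6-yne
Product: 11 (2E)-7-iodo-3-methylocta-2,7-dien-1-ol, via alkenylalane 10 (not isolated)
Conditions: Me3Al (2.5 equiv), Cp2ZrCl2 (0.25 equiv), CH2Cl2, 0 °C to rt; then (CH2O)n (4 equiv), THF, rt; aqueous work-up
Reagents that add atoms: trimethylaluminium, C[Al](C)C; paraformaldehyde (reacts as formaldehyde), C=O
Why: Zr-catalysed syn-carboalumination (Negishi carboalumination) puts methyl on the internal alkyne carbon and aluminium on the terminus, and trapping of the alkenylalane with formaldehyde with retention should give the (E)-trisubstituted allylic alcohol, the 2-iodoalkene being inert to Me3Al.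

Step 7
Reactants: 11 (2E)-7-iodo-3-methylocta-2,7-dien-1-ol
Product: 12 [(2S,3S)-3-(4-iodopent-4-en-1-yl)-3-methyloxiran-2-yl]methanol
Conditions: Ti(OiPr)4 (10 mol %), L-(+)-DIPT (12 mol %), t-BuOOH (2 equiv), 4 Å molecular sieves, CH2Cl2, −20 °C
Reagents that add atoms: tert-butyl hydroperoxide, CC(C)(C)OO
Why: Sharpless asymmetric epoxidation: the titanium tartrate complex binds the allylic hydroxyl and, with L-(+)-DIPT, delivers oxygen to the face of the (E)-alkene that gives the (2S,3S)-epoxy alcohol (C9 and C10 of the target), while the electron-poor, non-allylic iodoalkene is not epoxidised.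

Step 8
Reactants: 12 [(2S,3S)-3-(4-iodopent-4-en-1-yl)-3-methyloxiran-2-yl]methanol
Product: 13 (2R,3S)-3-(4-iodopent-4-en-1-yl)-3-methyloxirane-2-carbaldehyde
Conditions: Dess–Martin periodinane (1.3 equiv), NaHCO3 (5 equiv), CH2Cl2, 0 °C to rt
Reagents that add atoms: none
Why: Buffered Dess–Martin oxidation of a 2,3-epoxy alcohol gives the epoxy aldehyde without opening the epoxide or epimerising C10 (the descriptor changes to 2R only through the priority change).

Step 9
Reactants: 6 (5R)-5-[(3E)-5-bromo-4-methylpent-3-en-1-yl]-5-methyloxolan-2-one; 13 (2R,3S)-3-(4-iodopent-4-en-1-yl)-3-methyloxirane-2-carbaldehyde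
Product: 15 (5R)-5-{3-[hydroxy((2S,3S)-3-(4-iodopent-4-en-1-yl)-3-methyloxiran-2-yl)methyl]-4-methylpent-4-en-1-yl}-5-methyloxolan-2-one (mixture at C11/C12), via allylchromium reagent 14 (not isolated)
Conditions: CrCl2 (4 equiv), THF, 0 °C to rt
Reagents that add atoms: none
Why: Nozaki–Hiyama allylation: CrCl2 converts the allylic bromide into the allylchromium reagent, which adds to the aldehyde through its gamma carbon in a chair transition state and so forms C11–C12 together with the isopropenyl group, while the iodoalkene (no nickel salt present) and the lactone do not react; the two new centres are not controlled because both become sp2 later.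

Step 10
Reactants: 15 (5R)-5-{3-[hydroxy((2S,3S)-3-(4-iodopent-4-en-1-yl)-3-methyloxiran-2-yl)methyl]-4-methylpent-4-en-1-yl}-5-methyloxolan-2-one
Product: 16 (5R)-5-{3-[((2S,3S)-3-(4-iodopent-4-en-1-yl)-3-methyloxiran-2-yl)(triethylsilyloxy)methyl]-4-methylpent-4-en-1-yl}-5-methyloxolan-2-one
Conditions: Et3SiCl (1.5 equiv), imidazole (3 equiv), DMF, rt
Reagents that add atoms: chlorotriethylsilane, CC[Si](Cl)(CC)CC
Why: Imidazole-promoted silyl ether formation at the secondary alcohol removes the only acidic proton before the organolithium step and gives an ether that survives t-BuLi at low temperature.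

Step 11
Reactants: 16 (5R)-5-{3-[((2S,3S)-3-(4-iodopent-4-en-1-yl)-3-methyloxiran-2-yl)(triethylsilyloxy)methyl]-4-methylpent-4-en-1-yl}-5-methyloxolan-2-one
Product: 19 (1R,9S,10S)-9,10-epoxy-1,9-dimethyl-5-methylidene-4-oxo-12-(prop-1-en-2-yl)-11-(triethylsilyloxy)cyclotetradecyl acetate, via vinyllithium 17 (not isolated), via lithium alkoxide 18 (not isolated)
Conditions: t-BuLi (2.1 equiv), THF/Et2O/pentane 4:1:1 (2 mM), −100 °C, then −100 to −20 °C over 3 h; then Ac2O (6 equiv), −20 °C to rt
Reagents that add atoms: acetic anhydride, CC(=O)OC(C)=O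
Why: Proposed new method: iodine–lithium exchange at the 2-iodoalkene (C5) with two equivalents of t-BuLi is faster at −100 °C than addition of t-BuLi to the lactone, and the resulting vinyllithium 17 adds on warming to the only carbonyl group present, the lactone carbon C4, after which the lithium hemiketal collapses by cleavage of the C4–O ring bond to the enone and the tertiary C1 lithium alkoxide 18, which acetic anhydride acylates on oxygen. The closest known reaction types are the Parham cyclisation (halogen–lithium exchange then intramolecular acylation by an ester, shown for five- to seven-membered rings) and the intermolecular opening of gamma-lactones by one equivalent of an organolithium with trapping of the released alkoxide; a fourteen-membered closure in which the acyl donor ring opens has not been shown. The carbocycle closes in the 14-exo-trig mode at C4–C5 while the oxolanone ring opens, so the net event is a ring expansion that delivers ring, ketone and tertiary acetate together. No stereocentre is formed: the tetrahedral C4 is transient and C1 keeps its R configuration because the C1–O bond is never broken. The step needs exchange before carbonyl addition (iodide, −100 °C), ring closure before intermolecular acylation (2 mM, slow warming) and a single addition (the ketone stays masked as the lithium hemiketal at low temperature and bimolecular attack is suppressed by dilution). The substrate secures chemoselectivity because C11 is a silyl ether, the trisubstituted epoxide is inert to organolithiums at low temperature, and the only ester that could compete, the acetate, is introduced in the quench.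

Step 12
Reactants: 19 (1R,9S,10S)-9,10-epoxy-1,9-dimethyl-5-methylidene-4-oxo-12-(prop-1-en-2-yl)-11-(triethylsilyloxy)cyclotetradecyl acetate
Product: 20 (1R,5S,9S,10S)-9,10-epoxy-1,5,9-trimethyl-4-oxo-12-(prop-1-en-2-yl)-11-(triethylsilyloxy)cyclotetradecyl acetate
Conditions: Ru(OAc)2[(S)-BINAP] (2 mol %), H2 (50 atm), CH2Cl2/MeOH 5:1, rt
Reagents that add atoms: none
Why: Asymmetric hydrogenation of an alpha-methylene ketone with a BINAP–Ru dicarboxylate: the ketone oxygen anchors the substrate on ruthenium and the ligand selects the face of C5=CH2 to which hydrogen is delivered, so C5 is set under catalyst control (antipode chosen as stated in the remark), and the isopropenyl group, which has no anchoring group, the epoxide and the acetate are expected to persist.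

Step 13
Reactants: 20 (1R,5S,9S,10S)-9,10-epoxy-1,5,9-trimethyl-4-oxo-12-(prop-1-en-2-yl)-11-(triethylsilyloxy)cyclotetradecyl acetate
Product: 21 (1R,5S,9S,10S)-9,10-epoxy-11-hydroxy-1,5,9-trimethyl-4-oxo-12-(prop-1-en-2-yl)cyclotetradecyl acetate
Conditions: TBAF (1.5 equiv), AcOH (1.5 equiv), THF, 0 °C
Reagents that add atoms: none
Why: Fluoride-mediated cleavage of the triethylsilyl ether, buffered with acetic acid so that the tertiary acetate, the epoxide and the epimerisable C5 are not exposed to base.

Step 14
Reactants: 21 (1R,5S,9S,10S)-9,10-epoxy-11-hydroxy-1,5,9-trimethyl-4-oxo-12-(prop-1-en-2-yl)cyclotetradecyl acetate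
Product: 22 (1R,5S,9S,10R)-9,10-epoxy-1,5,9-trimethyl-4,11-dioxo-12-(prop-1-en-2-yl)cyclotetradecyl acetate
Conditions: Dess–Martin periodinane (1.5 equiv), NaHCO3 (5 equiv), CH2Cl2, 0 °C to rt
Reagents that add atoms: none
Why: Dess–Martin oxidation of the secondary alcohol to the epoxy ketone under buffered, near-neutral conditions that leave C5 and the deconjugated alkene in place and erase the C11 stereocentre.

Step 15
Reactants: 22 (1R,5S,9S,10R)-9,10-epoxy-1,5,9-trimethyl-4,11-dioxo-12-(prop-1-en-2-yl)cyclotetradecyl acetate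
Product: 23 (1R,5S,9S,10R)-9,10-epoxy-1,5,9-trimethyl-4,11-dioxo-12-(propan-2-ylidene)cyclotetradecyl acetate (CNP0229580.1)
Conditions: DBU (0.2 equiv), CH2Cl2, 0 °C
Reagents that add atoms: none
Why: Base-catalysed isomerisation of a beta,gamma-unsaturated ketone to the conjugated enone (the isopulegone-to-pulegone type of shift): DBU removes the doubly activated C12–H (alpha to the ketone and allylic) and reprotonation at the CH2 terminus gives the tetrasubstituted isopropylidene enone, which erases C12 and converges the diastereomers, while the much less acidic C5–H is left alone at 0 °C.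

**Compound list**
1 | (R)-linalool, (3R)-3,7-dimethylocta-1,6-dien-3-ol | C=C[C@](C)(O)CCC=C(C)C | starting material
2 | (4R)-4-hydroxy-4,8-dimethylnon-7-enal | O=CCC[C@](C)(O)CCC=C(C)C | intermediate
3 | (5R)-5-methyl-5-(4-methylpent-3-en-1-yl)oxolan-2-ol (C2 epimers) | OC1CC[C@@](C)(CCC=C(C)C)O1 | intermediate
4 | (5R)-5-methyl-5-(4-methylpent-3-en-1-yl)oxolan-2-one | O=C1CC[C@@](C)(CCC=C(C)C)O1 | intermediate
5 | (5R)-5-[(3E)-5-hydroxy-4-methylpent-3-en-1-yl]-5-methyloxolan-2-one | O=C1CC[C@@](C)(CC/C=C(\C)CO)O1 | intermediate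
6 | (5R)-5-[(3E)-5-bromo-4-methylpent-3-en-1-yl]-5-methyloxolan-2-one | O=C1CC[C@@](C)(CC/C=C(\C)CBr)O1 | intermediate
7 | hepta-1,6-diyne | C#CCCCC#C | starting material
8 | 9-[(1Z)-2-iodohept-1-en-6-yn-1-yl]-9-borabicyclo[3.3.1]nonane | I/C(CCCC#C)=C\B1C2CCCC1CCC2 | intermediate
9 | 2-iodohept-1-en-6-yne | C=C(I)CCCC#C | intermediate
10 | [(1E)-6-iodo-2-methylhepta-1,6-dien-1-yl]dimethylalumane | C=C(I)CCC/C(C)=C/[Al](C)C | intermediate
11 | (2E)-7-iodo-3-methylocta-2,7-dien-1-ol | C=C(I)CCC/C(C)=C/CO | intermediate
12 | [(2S,3S)-3-(4-iodopent-4-en-1-yl)-3-methyloxiran-2-yl]methanol | C=C(I)CCC[C@]1(C)O[C@H]1CO | intermediate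
13 | (2R,3S)-3-(4-iodopent-4-en-1-yl)-3-methyloxirane-2-carbaldehyde | C=C(I)CCC[C@]1(C)O[C@H]1C=O | intermediate
14 | dichloro{(2E)-2-methyl-5-[(2R)-2-methyl-5-oxooxolan-2-yl]pent-2-en-1-yl}chromium | O=C1CC[C@@](C)(CC/C=C(\C)C[Cr](Cl)Cl)O1 | intermediate
15 | (5R)-5-{3-[hydroxy((2S,3S)-3-(4-iodopent-4-en-1-yl)-3-methyloxiran-2-yl)methyl]-4-methylpent-4-en-1-yl}-5-methyloxolan-2-one (mixture at C11/C12) | O=C1CC[C@@](C)(CCC(C(C)=C)C(O)[C@@H]2O[C@@]2(C)CCCC(I)=C)O1 | intermediate
16 | (5R)-5-{3-[((2S,3S)-3-(4-iodopent-4-en-1-yl)-3-methyloxiran-2-yl)(triethylsilyloxy)methyl]-4-methylpent-4-en-1-yl}-5-methyloxolan-2-one | O=C1CC[C@@](C)(CCC(C(C)=C)C(O[Si](CC)(CC)CC)[C@@H]2O[C@@]2(C)CCCC(I)=C)O1 | intermediate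
17 | (5R)-5-{3-[((2S,3S)-3-(4-lithiopent-4-en-1-yl)-3-methyloxiran-2-yl)(triethylsilyloxy)methyl]-4-methylpent-4-en-1-yl}-5-methyloxolan-2-one | O=C1CC[C@@](C)(CCC(C(C)=C)C(O[Si](CC)(CC)CC)[C@@H]2O[C@@]2(C)CCCC([Li])=C)O1 | intermediate
18 | lithium (1R,9S,10S)-9,10-epoxy-1,9-dimethyl-5-methylidene-4-oxo-12-(prop-1-en-2-yl)-11-(triethylsilyloxy)cyclotetradecan-1-olate | [Li]O[C@@]1(C)CCC(=O)C(=C)CCC[C@]2(C)O[C@H]2C(O[Si](CC)(CC)CC)C(C(C)=C)CC1 | intermediate
19 | (1R,9S,10S)-9,10-epoxy-1,9-dimethyl-5-methylidene-4-oxo-12-(prop-1-en-2-yl)-11-(triethylsilyloxy)cyclotetradecyl acetate | CC(=O)O[C@@]1(C)CCC(=O)C(=C)CCC[C@]2(C)O[C@H]2C(O[Si](CC)(CC)CC)C(C(C)=C)CC1 | intermediate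
20 | (1R,5S,9S,10S)-9,10-epoxy-1,5,9-trimethyl-4-oxo-12-(prop-1-en-2-yl)-11-(triethylsilyloxy)cyclotetradecyl acetate | CC(=O)O[C@@]1(C)CCC(=O)[C@@H](C)CCC[C@]2(C)O[C@H]2C(O[Si](CC)(CC)CC)C(C(C)=C)CC1 | intermediate
21 | (1R,5S,9S,10S)-9,10-epoxy-11-hydroxy-1,5,9-trimethyl-4-oxo-12-(prop-1-en-2-yl)cyclotetradecyl acetate | CC(=O)O[C@@]1(C)CCC(=O)[C@@H](C)CCC[C@]2(C)O[C@H]2C(O)C(C(C)=C)CC1 | intermediate
22 | (1R,5S,9S,10R)-9,10-epoxy-1,5,9-trimethyl-4,11-dioxo-12-(prop-1-en-2-yl)cyclotetradecyl acetate | CC(=O)O[C@@]1(C)CCC(=O)[C@@H](C)CCC[C@]2(C)O[C@H]2C(=O)C(C(C)=C)CC1 | intermediate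
23 | (1R,5S,9S,10R)-9,10-epoxy-1,5,9-trimethyl-4,11-dioxo-12-(propan-2-ylidene)cyclotetradecyl acetate (CNP0229580.1) | CC(=O)O[C@@]1(C)CCC(=O)[C@@H](C)CCC[C@]2(C)O[C@H]2C(=O)C(=C(C)C)CC1 | target

**Totals**
Total step count: 15. Longest linear sequence: 11 steps (steps 1–4 or 5–8, then 9–15).

**Steps most likely to fail**

Step 11. What may go wrong: proton transfer from the lactone alpha-CH2 to the vinyllithium before acylation, intermolecular acylation leading to oligomers, or acetyl capture at the bridged hemiketal oxygen instead of the ring-opened tertiary alkoxide. The fallback uses known chemistry, sets out from 16 and comes back at 19. Reduction of 16 with i-Bu2AlH (1.1 equiv, toluene, −78 °C) would give the lactol (5R)-5-{3-[((2S,3S)-3-(4-iodopent-4-en-1-yl)-3-methyloxiran-2-yl)(triethylsilyloxy)methyl]-4-methylpent-4-en-1-yl}-5-methyloxolan-2-ol F1, the masked C4 aldehyde. An intramolecular Nozaki–Hiyama–Kishi reaction of its open hydroxy aldehyde form (CrCl2, NiCl2 1 mol %, DMSO/THF, 3 mM, rt) would close the same C4–C5 bond and give the allylic diol (1R,9S,10S)-9,10-epoxy-1,9-dimethyl-5-methylidene-12-(prop-1-en-2-yl)-11-(triethylsilyloxy)cyclotetradecane-1,4-diol F2 as C4 epimers. MnO2 (CH2Cl2, rt) would oxidise only the secondary allylic alcohol to the hydroxy enone (1R,9S,10S)-9,10-epoxy-4-hydroxy-4,10-dimethyl-14-methylidene-7-(prop-1-en-2-yl)-8-(triethylsilyloxy)cyclotetradecan-1-one F3 (in ring numbering: 1-hydroxy, 4-oxo, 5-methylidene). Acetylation of the tertiary C1 hydroxyl (Ac2O, DMAP, Et3N, CH2Cl2, 40 °C) would then return to 19.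

Step 12. What may go wrong: poor facial selectivity at C5 in the conformationally mobile macrocycle, or competing saturation of the isopropenyl group. The fallback sets out from 19 and comes back at 20. Conjugate reduction with [(Ph3P)CuH]6 (wet benzene, rt) delivers hydride only to the enone CH2 terminus and protonates the copper enolate without facial control, which should give 20 together with its C5 epimer (1R,5R,9S,10S)-9,10-epoxy-1,5,9-trimethyl-4-oxo-12-(prop-1-en-2-yl)-11-(triethylsilyloxy)cyclotetradecyl acetate F4. The epimers are separated by chromatography, F4 is re-equilibrated through the C4 enolate (DBU, toluene, rt) and separated again; this is possible at this stage because C5 is the only epimerisable centre (C11 is still a silyl ether).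

Step 15. What may go wrong: epimerisation at C5 through enolisation of the C4 ketone, or base-induced opening of the epoxide from the C11 enolate side. The fallback sets out from 22 and comes back at 23 and makes no new compound (F0). The alkene is moved by a radical, non-basic hydrogen-atom-transfer isomerisation instead of enolisation: Co(salen)Cl (trivalent cobalt, 5 mol %) and PhSiH3 (10 mol %) in benzene at rt. The cobalt hydride adds a hydrogen atom to the CH2 terminus of the isopropenyl group, and the tertiary radical loses the C12 hydrogen atom to cobalt, which gives the conjugated tetrasubstituted alkene without touching C5–H.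

**Further compounds**
F1 | step 11 | (5R)-5-{3-[((2S,3S)-3-(4-iodopent-4-en-1-yl)-3-methyloxiran-2-yl)(triethylsilyloxy)methyl]-4-methylpent-4-en-1-yl}-5-methyloxolan-2-ol | OC1CC[C@@](C)(CCC(C(C)=C)C(O[Si](CC)(CC)CC)[C@@H]2O[C@@]2(C)CCCC(I)=C)O1
F2 | step 11 | (1R,9S,10S)-9,10-epoxy-1,9-dimethyl-5-methylidene-12-(prop-1-en-2-yl)-11-(triethylsilyloxy)cyclotetradecane-1,4-diol | O[C@@]1(C)CCC(O)C(=C)CCC[C@]2(C)O[C@H]2C(O[Si](CC)(CC)CC)C(C(C)=C)CC1
F3 | step 11 | (1R,9S,10S)-9,10-epoxy-1-hydroxy-1,9-dimethyl-5-methylidene-12-(prop-1-en-2-yl)-11-(triethylsilyloxy)cyclotetradecan-4-one (ring numbering of the route) | O[C@@]1(C)CCC(=O)C(=C)CCC[C@]2(C)O[C@H]2C(O[Si](CC)(CC)CC)C(C(C)=C)CC1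
F4 | step 12 | (1R,5R,9S,10S)-9,10-epoxy-1,5,9-trimethyl-4-oxo-12-(prop-1-en-2-yl)-11-(triethylsilyloxy)cyclotetradecyl acetate | CC(=O)O[C@@]1(C)CCC(=O)[C@H](C)CCC[C@]2(C)O[C@H]2C(O[Si](CC)(CC)CC)C(C(C)=C)CC1
F0 | step 15 | none | none
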